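**Assumption:** the target SMILES has no stereocentre or stereogenic axis, so "single enantiomer" is read as the one achiral constitution drawn; no stereocontrol is needed.

## Retrosynthetic overview

1. Target ⇐ its 5-O-methyl-3'-O-benzyl ether; one final BCl3 step removes both groups, with the peri carbonyl singling out the 5-OMe.
2. Ring C is the only ring built and is formed last, from a ring A salicylaldehyde and a ring B aryl ynamide: C4–C3 by rhodium-catalysed hydroacylation, O1–C2 by oxa-Michael addition and loss of sulfonamide (proposed new annulation).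
3. Ring A salicylaldehyde (benzene ring bought intact) ⇐ 3,4,5-trimethoxyphenol by bromination, copper-catalysed methoxylation and ortho-formylation.
4. Ring B ynamide (benzene ring bought intact) ⇐ 2,3-dihydroxybenzaldehyde by 3-O-benzylation, 2-O-methylation, dibromo-olefination and copper-catalysed N-alkynylation.

## Route

Step 1
Reactants: 1 3,4,5-trimethoxyphenol
Product: 2 2-bromo-3,4,5-trimethoxyphenol
Conditions: NBS (1.0 equiv), CH2Cl2, −78 → 0 °C
Reagents that add atoms: N-bromosuccinimide, O=C1CCC(=O)N1Br
Why: Electrophilic aromatic bromination at one of the two equivalent free positions (ortho to OH, para to OMe); one equivalent of NBS at low temperature limits dibromination.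

Step 2
Reactants: 2 2-bromo-3,4,5-trimethoxyphenol
Product: 3 2,3,4,5-tetramethoxyphenol
Conditions: NaOMe (6 equiv, 25% in MeOH), CuBr (0.2 equiv), DMF, 110 °C
Reagents that add atoms: sodium methoxide, [Na+].[O-]C
Why: Ullmann-type copper-catalysed methoxylation of an aryl bromide, the reaction type that converts unprotected ortho-bromophenols such as 5-bromovanillin into ortho-methoxyphenols.

Step 3
Reactants: 3 2,3,4,5-tetramethoxyphenol
Product: 5 2-hydroxy-3,4,5,6-tetramethoxybenzaldehyde, via salicyl alcohol 4 (not isolated)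
Conditions: MgCl2 (2 equiv), Et3N (4 equiv), (CH2O)n (6 equiv), MeCN, reflux; aq. HCl work-up
Reagents that add atoms: formaldehyde (from paraformaldehyde), C=O
Why: Magnesium-phenoxide-directed ortho-formylation (Casnati–Skattebøl reaction) at the single free ring position, with a second formaldehyde acting as hydride acceptor to oxidise 4 to the aldehyde.

Step 4
Reactants: 6 2,3-dihydroxybenzaldehyde
Product: 7 3-(benzyloxy)-2-hydroxybenzaldehyde
Conditions: NaH (2.2 equiv), DMSO, rt; then BnBr (1.0 equiv), rt
Reagents that add atoms: benzyl bromide, BrCc1ccccc1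
Why: Williamson etherification of the dianion, in which the 3-phenoxide (not conjugated to or chelated by the formyl group) is the more nucleophilic oxygen and takes the single equivalent of benzyl bromide.

Step 5
Reactants: 7 3-(benzyloxy)-2-hydroxybenzaldehyde
Product: 8 3-(benzyloxy)-2-methoxybenzaldehyde
Conditions: MeI (1.5 equiv), K2CO3 (2 equiv), DMF, 40 °C
Reagents that add atoms: iodomethane, CI
Why: Williamson O-methylation of the remaining phenol, which fixes the 2'-OMe/3'-O-protected pattern of ring B.

Step 6
Reactants: 8 3-(benzyloxy)-2-methoxybenzaldehyde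
Product: 9 1-(benzyloxy)-3-(2,2-dibromoethenyl)-2-methoxybenzene
Conditions: CBr4 (2 equiv), PPh3 (4 equiv), CH2Cl2, 0 °C
Reagents that add atoms: carbon tetrabromide, BrC(Br)(Br)Br
Why: Corey–Fuchs (Ramirez) dibromo-olefination, a Wittig-type reaction of the aldehyde that tolerates aryl ethers.

Step 7
Reactants: 9 1-(benzyloxy)-3-(2,2-dibromoethenyl)-2-methoxybenzene
Product: 10 N-{[3-(benzyloxy)-2-methoxyphenyl]ethynyl}-N,4-dimethylbenzenesulfonamide
Conditions: TsNHMe (1.0 equiv), CuI (12 mol %), DMEDA (18 mol %), Cs2CO3 (4 equiv), DMF, 70 °C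
Reagents that add atoms: N-methyl-4-methylbenzenesulfonamide, CNS(=O)(=O)c1ccc(C)cc1
Why: Copper-catalysed Ullmann-type N-alkynylation of a sulfonamide with a 1,1-dibromoalkene (C–N coupling plus dehydrobromination), a general ynamide synthesis.

Step 8
Reactants: 5 2-hydroxy-3,4,5,6-tetramethoxybenzaldehyde, 10 N-{[3-(benzyloxy)-2-methoxyphenyl]ethynyl}-N,4-dimethylbenzenesulfonamide
Product: 12 3-[3-(benzyloxy)-2-methoxyphenyl]-5,6,7,8-tetramethoxy-4H-chromen-4-one, via (E)-sulfonamido enone 11 (not isolated)
Conditions: [Rh(cod)OH]2 (2.5 mol %), DPEphos (5.5 mol %), PhMe, 60 °C; then DBU (0.2 equiv), 80 °C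
Reagents that add atoms: none
Why: Proposed new method: a phenoxide-directed rhodium-catalysed hydroacylation of an aryl ynamide telescoped with oxa-Michael/E1cB ring closure, in which the ynamide is an arylacetaldehyde-level two-carbon unit and its sulfonamide a traceless leaving group; the phenol of 5 protonates the Rh–OH precatalyst, the resulting monovalent rhodium phenoxide inserts into the ortho formyl C–H to give a five-membered acyl(hydrido) chelate of trivalent rhodium that resists decarbonylation, the hydride migrates to the electrophilic N-bearing carbon of the keteniminium-polarised alkyne so that rhodium sits on the aryl-bearing carbon, C–C reductive elimination forges C4–C3 (syn addition, hence E-configured 11), and DBU then triggers 6-endo phenoxide addition to the sulfonamido-bearing carbon and expulsion of TsNMe− to close ring C; the closest known reaction types are the chelation-assisted rhodium-catalysed hydroacylation of alkynes by salicylaldehydes, the hydroacylation of ynamides to β-enaminones by other chelating aldehydes, and the cyclisation of 2-hydroxyaryl enaminones to chromones, but their union on a salicylaldehyde/aryl-ynamide pair to give an isoflavone has not been shown.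

Step 9
Reactants: 12 3-[3-(benzyloxy)-2-methoxyphenyl]-5,6,7,8-tetramethoxy-4H-chromen-4-one
Product: 13 5-hydroxy-3-(3-hydroxy-2-methoxyphenyl)-6,7,8-trimethoxy-4H-chromen-4-one (5,3'-dihydroxy-6,7,8,2'-tetramethoxyisoflavone)
Conditions: BCl3 (5 equiv, 1 M in CH2Cl2), C6HMe5 (3 equiv), CH2Cl2, −78 → 0 °C; then MeOH, aq. HCl
Reagents that add atoms: none
Why: BCl3 cleaves the benzyl ether at −78 °C (benzyl cation trapped by pentamethylbenzene in a Friedel–Crafts alkylation) and, on warming, only the 5-OMe through its six-membered boron chelate with the C4 carbonyl (chelation-controlled Lewis-acid demethylation), leaving the unchelated 6-, 7-, 8- and 2'-OMe groups intact.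

## Compound list

1 | 3,4,5-trimethoxyphenol | COc1cc(O)cc(OC)c1OC | starting material
2 | 2-bromo-3,4,5-trimethoxyphenol | COc1cc(O)c(Br)c(OC)c1OC | intermediate
3 | 2,3,4,5-tetramethoxyphenol | COc1cc(O)c(OC)c(OC)c1OC | intermediate
4 | 2-(hydroxymethyl)-3,4,5,6-tetramethoxyphenol (salicyl alcohol, present as its magnesium phenoxide) | OCc1c(O)c(OC)c(OC)c(OC)c1OC | intermediate (not isolated)
5 | 2-hydroxy-3,4,5,6-tetramethoxybenzaldehyde | O=Cc1c(O)c(OC)c(OC)c(OC)c1OC | intermediate
6 | 2,3-dihydroxybenzaldehyde | O=Cc1cccc(O)c1O | starting material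
7 | 3-(benzyloxy)-2-hydroxybenzaldehyde | O=Cc1cccc(OCc2ccccc2)c1O | intermediate
8 | 3-(benzyloxy)-2-methoxybenzaldehyde | O=Cc1cccc(OCc2ccccc2)c1OC | intermediate
9 | 1-(benzyloxy)-3-(2,2-dibromoethenyl)-2-methoxybenzene | BrC(Br)=Cc1cccc(OCc2ccccc2)c1OC | intermediate
10 | N-{[3-(benzyloxy)-2-methoxyphenyl]ethynyl}-N,4-dimethylbenzenesulfonamide | CN(C#Cc1cccc(OCc2ccccc2)c1OC)S(=O)(=O)c1ccc(C)cc1 | intermediate
11 | (E)-2-[3-(benzyloxy)-2-methoxyphenyl]-1-(2-hydroxy-3,4,5,6-tetramethoxyphenyl)-3-[methyl(4-methylbenzenesulfonyl)amino]prop-2-en-1-one | COc1c(OCc2ccccc2)cccc1/C(C(=O)c1c(O)c(OC)c(OC)c(OC)c1OC)=C\N(C)S(=O)(=O)c1ccc(C)cc1 | intermediate (not isolated)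
12 | 3-[3-(benzyloxy)-2-methoxyphenyl]-5,6,7,8-tetramethoxy-4H-chromen-4-one | COc1c(OCc2ccccc2)cccc1-c1coc2c(OC)c(OC)c(OC)c(OC)c2c1=O | intermediate
13 | 5-hydroxy-3-(3-hydroxy-2-methoxyphenyl)-6,7,8-trimethoxy-4H-chromen-4-one | COc1c(O)cccc1-c1coc2c(OC)c(OC)c(OC)c(O)c2c1=O | target

## Step count and risk

Total step count: 9 (steps 1–3 for ring A, steps 4–7 for ring B, steps 8–9 after convergence).
Longest linear sequence: 6 steps (6 → 7 → 8 → 9 → 10 → 12 → 13).

The three steps most likely to fail:

**Step 8 (proposed new annulation).** The risks are reversed regiochemistry of hydride insertion, O–H addition of the phenol across the ynamide, and adventitious ynamide hydration. The fallback is the known deoxybenzoin route; it sets out from ynamide 10 (with phenol 3 as partner) and comes back to the route at 12. Ynamide 10 is hydrated with catalytic TsOH·H2O in wet MeCN at rt to 2-[3-(benzyloxy)-2-methoxyphenyl]-N-methyl-N-(4-methylbenzenesulfonyl)acetamide F1. This activated amide is saponified with LiOH in THF/H2O to [3-(benzyloxy)-2-methoxyphenyl]acetic acid F2. Phenol 3 is C-acylated with F2 at its only free position (BF3·OEt2, 70 °C, Friedel–Crafts/Fries acylation) to give 2-[3-(benzyloxy)-2-methoxyphenyl]-1-(2-hydroxy-3,4,5,6-tetramethoxyphenyl)ethan-1-one F3. Heating F3 with DMF dimethyl acetal in THF at 65 °C adds C2 and closes ring C to give 12.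

**Step 2 (methoxylation of a doubly ortho-flanked, very electron-rich bromophenol).** The risks are slow substitution and hydrodebromination. The fallback avoids aryl halide substitution altogether; it sets out from 1 and comes back to the route at 5. Phenol 1 is oxidised with IBX in DMF at rt to 3,4,5-trimethoxycyclohexa-3,5-diene-1,2-dione F4, which is reduced in the same flask with aqueous Na2S2O4 to 3,4,5-trimethoxybenzene-1,2-diol F5. Exhaustive methylation (Me2SO4, K2CO3, acetone, reflux) gives pentamethoxybenzene F6. Rieche formylation (Cl2CHOMe, TiCl4, CH2Cl2, 0 °C) at the single ring C–H gives 2,3,4,5,6-pentamethoxybenzaldehyde F7. One of the two equivalent ortho methyl ethers is then removed through the carbonyl chelate (BCl3, 1.1 equiv, CH2Cl2, −20 °C) to give 5.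

**Step 9 (one-pot global deprotection).** The risks are over-demethylation at 6-OMe or 2'-OMe, which sit next to boron-bound oxygens, and C-benzylation of the electron-rich rings. The fallback is a staged, orthogonal deprotection without a Lewis acid; it sets out from 12 and comes back at 13. The benzyl ether of 12 is hydrogenolysed (H2 1 atm, Pd/C, EtOAc–MeOH, rt, stopped after one equivalent) to 3-(3-hydroxy-2-methoxyphenyl)-5,6,7,8-tetramethoxy-4H-chromen-4-one F8. The 5-OMe alone is then cleaved by Brønsted acid assisted by the peri carbonyl (conc. HCl, EtOH, reflux) to give 13.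

## Further compounds

F1 | step 8 | 2-[3-(benzyloxy)-2-methoxyphenyl]-N-methyl-N-(4-methylbenzenesulfonyl)acetamide | CN(C(=O)Cc1cccc(OCc2ccccc2)c1OC)S(=O)(=O)c1ccc(C)cc1
F2 | step 8 | [3-(benzyloxy)-2-methoxyphenyl]acetic acid | OC(=O)Cc1cccc(OCc2ccccc2)c1OC
F3 | step 8 | 2-[3-(benzyloxy)-2-methoxyphenyl]-1-(2-hydroxy-3,4,5,6-tetramethoxyphenyl)ethan-1-one | COc1c(OCc2ccccc2)cccc1CC(=O)c1c(O)c(OC)c(OC)c(OC)c1OC
F4 | step 2 | 3,4,5-trimethoxycyclohexa-3,5-diene-1,2-dione | O=C1C(=O)C(OC)=C(OC)C(OC)=C1
F5 | step 2 | 3,4,5-trimethoxybenzene-1,2-diol | COc1cc(O)c(O)c(OC)c1OC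
F6 | step 2 | pentamethoxybenzene | COc1cc(OC)c(OC)c(OC)c1OC
F7 | step 2 | 2,3,4,5,6-pentamethoxybenzaldehyde | O=Cc1c(OC)c(OC)c(OC)c(OC)c1OC
F8 | step 9 | 3-(3-hydroxy-2-methoxyphenyl)-5,6,7,8-tetramethoxy-4H-chromen-4-one | COc1c(O)cccc1-c1coc2c(OC)c(OC)c(OC)c(OC)c2c1=O
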